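**Strategy.** The benzene ring is taken apart into an open-chain tetraketide. Its 1,3,5-pattern (C1 bearing the side chain, C3 and C5 bearing OH, C2, C4 and C6 bearing H) is the alternating carbonyl/methylene pattern of a 3,5,7-trioxo ester whose C2 is folded onto C7. One base-mediated aldol condensation forges the C2–C7 bond, closes the only ring and aromatizes it to a 6-alkyl-2,4-dihydroxybenzoate; the ester carbon is later expelled as CO2. The precursor, methyl (23S)-23-silyloxy-3,5,7-trioxotetracosanoate, comes from a C18 (S)-17-silyloxy acid, built from (S)-propylene oxide and 1-hexadecyne, and from methyl 3,5-dioxohexanoate.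

Key step: step 6

Remarks on the chemistry:
- Assumption: (S)-propylene oxide, 1-hexadecyne and methyl 3,5-dioxohexanoate are purchased.
- Compounds 11 and 12 are drawn as keto tautomers although both will be largely enolized. Compound 11 is taken on after extractive work-up without chromatography.
- The CIP order at the carbinol carbon (O > CH2 > CH3 > H) never changes, so the descriptor stays (S) from 1 to 16.
- 1-Hexadecyne is chosen so that a single oxidative cleavage of the zipped C19 alkyne gives the C18 acid directly.

**Step 1**
Reactants: 1 (S)-propylene oxide; 2 1-hexadecyne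
Product: 4 (S)-nonadec-4-yn-2-ol, via lithium hexadec-1-yn-1-ide 3 (not isolated)
Conditions: 2, n-BuLi, THF, −78 °C; BF3·OEt2, −78 °C; then 1, −78 °C; H2O quench
Reagents that add atoms: none
Why: Yamaguchi–Hirao alkynylation, in which the lithium acetylide opens the BF3-activated epoxide by SN2 attack at its unsubstituted CH2, so the (S)-stereocentre bought in 1 (the only one of the target) is not a reacting centre and keeps its configuration.

**Step 2**
Reactants: 4 (S)-nonadec-4-yn-2-ol
Product: 5 (S)-nonadec-18-yn-2-ol
Conditions: KH, H2N(CH2)3NH2, rt (gives KNH(CH2)3NH2); then 4, THF, 0 °C to rt; H2O quench at 0 °C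
Reagents that add atoms: none
Why: Alkyne zipper reaction, in which KNH(CH2)3NH2 walks the triple bond along the chain through propargyl/allenyl anion equilibria until it is removed irreversibly as the terminal acetylide, while migration past C3 is impossible because the alkoxide-bearing C2 cannot be deprotonated, so the (S)-centre should survive.

**Step 3**
Reactants: 5 (S)-nonadec-18-yn-2-ol
Product: 6 (S)-tert-butyldimethyl(nonadec-18-yn-2-yloxy)silane
Conditions: TBSCl, imidazole, DMF, rt
Reagents that add atoms: tert-butyldimethylsilyl chloride (TBSCl), CC(C)(C)[Si](C)(C)Cl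
Why: Imidazole-promoted silylation of a secondary alcohol (silyl ether formation), which masks the hydroxyl against CDI and the trianion of step 5 and should be stable to steps 4 to 6.

**Step 4**
Reactants: 6 (S)-tert-butyldimethyl(nonadec-18-yn-2-yloxy)silane
Product: 7 (S)-17-(tert-butyldimethylsilyloxy)octadecanoic acid
Conditions: RuCl3·xH2O (cat.), NaIO4, EtOAc/MeCN/H2O, 0 °C to rt
Reagents that add atoms: sodium periodate, [Na+].[O-]I(=O)(=O)=O; water, O
Why: Ruthenium tetroxide, generated catalytically from RuCl3 by NaIO4, cleaves the terminal alkyne oxidatively to the carboxylic acid with loss of the terminal carbon as CO2, so the C19 chain is trimmed to exactly C18 while saturated methylenes and the silyl ether should not react at a comparable rate.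

**Step 5**
Reactants: 7 (S)-17-(tert-butyldimethylsilyloxy)octadecanoic acid; 8 methyl 3,5-dioxohexanoate
Product: 11 methyl (23S)-23-(tert-butyldimethylsilyloxy)-3,5,7-trioxotetracosanoate, via acyl imidazolide 9 (not isolated), via trilithium trianion 10 (not isolated)
Conditions: 7, CDI, THF, rt; 8 (2.5 equiv), LiN(i-Pr)2 (commercial solution, 3.3 equiv per 8), THF, −78 to 0 °C; solution of 9 added at −78 °C, then to −20 °C; AcOH quench
Reagents that add atoms: 1,1'-carbonyldiimidazole (CDI), O=C(n1ccnc1)n1ccnc1 (supplies only the imidazol-1-yl group of 9, which is expelled when 11 forms; every heavy atom of 11 comes from 7 and 8)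
Why: Claisen-type C-acylation of a 1,3,5-tricarbonyl trianion by an acyl imidazolide, in which the C6 carbanion of 10, formed last from the least acidic site, is the most nucleophilic position and should alone attack 9, while the excess of 10 absorbs the protons of the released imidazole and of the more acidic product.

**Step 6**
Reactants: 11 methyl (23S)-23-(tert-butyldimethylsilyloxy)-3,5,7-trioxotetracosanoate
Product: 13 methyl 2,4-dihydroxy-6-[(16S)-16-(tert-butyldimethylsilyloxy)heptadecyl]benzoate, via cyclic aldol adduct 12 (not isolated)
Conditions: Cs2CO3 (2 equiv), MeOH, 0 °C to rt; then AcOH, rt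
Reagents that add atoms: none
Why: Carbonate reversibly ionizes the acidic methylenes of 11; the C4 and C6 enolates (each between two ketones) are the more stable but have no ketone within six-ring reach, whereas the C2 enolate, stabilized by the ester and the C3 ketone, adds to the C7 ketone in an intramolecular aldol reaction that forms the C2–C7 bond and gives 12. Loss of the C7 hydroxyl as water and enolization of the C3 and C5 carbonyls then give the benzene ring, an irreversible thermodynamic sink. The closest known reaction type is the base-induced aldol aromatization of 3,5,7-triketo esters to 6-substituted 2,4-dihydroxybenzoates, the laboratory counterpart of orsellinate-type polyketide cyclization. The single carbocycle closes in a 6-(enolendo)-exo-trig mode, the C2=C3 enolate lying inside the new ring and the C7 carbonyl oxygen outside it. No stereocentre remains from the step (the two transient centres of 12 vanish on aromatization), and the (S)-silyloxy carbon, fifteen methylenes away, is not involved. The step needs C2-to-C7 aldol closure to beat C6-to-C1 Claisen closure, C8-to-C3 aldol closure and lactonization of the C5 enol onto the ester; a ketone being a better acceptor than the ester, C8–H being far less acidic than C2–H, and a mild non-chelating base in methanol (methyl ester matched to the solvent) in place of a chelating magnesium alkoxide should secure this.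

**Step 7**
Reactants: 13 methyl 2,4-dihydroxy-6-[(16S)-16-(tert-butyldimethylsilyloxy)heptadecyl]benzoate
Product: 16 Hansfordiol A [5-[(16S)-16-hydroxyheptadecyl]benzene-1,3-diol], via resorcylic acid 14 (not isolated), via silylated alkylresorcinol 15 (not isolated)
Conditions: KOH (10 equiv), MeOH/THF/H2O (degassed), reflux, Ar; then aq. HCl to pH 1, 50 °C
Reagents that add atoms: potassium hydroxide, [K+].[OH-] (its oxygen is found only in the carboxyl group of 14 and leaves again as CO2; 16 itself gains hydrogen only)
Why: Hot aqueous-methanolic KOH should saponify the hindered ester, the resulting beta-resorcylate (ring carbon C1 activated by ortho and para oxygen donors) should lose CO2 by ipso protonation (protodecarboxylation) in the hot alkaline medium and on acidification, and the aqueous HCl then hydrolyses the secondary silyl ether, so one pot should deliver 16 with the remote carbinol centre untouched.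

**Compound list**
1 | (S)-propylene oxide [(S)-2-methyloxirane] | C[C@H]1CO1 | starting material
2 | 1-hexadecyne | C#CCCCCCCCCCCCCCC | starting material
3 | lithium hexadec-1-yn-1-ide (not isolated) | [Li+].[C-]#CCCCCCCCCCCCCCC | intermediate
4 | (S)-nonadec-4-yn-2-ol | C[C@H](O)CC#CCCCCCCCCCCCCCC | intermediate
5 | (S)-nonadec-18-yn-2-ol | C[C@H](O)CCCCCCCCCCCCCCCC#C | intermediate
6 | (S)-tert-butyldimethyl(nonadec-18-yn-2-yloxy)silane | C[C@H](O[Si](C)(C)C(C)(C)C)CCCCCCCCCCCCCCCC#C | intermediate
7 | (S)-17-(tert-butyldimethylsilyloxy)octadecanoic acid | C[C@H](O[Si](C)(C)C(C)(C)C)CCCCCCCCCCCCCCCC(=O)O | intermediate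
8 | methyl 3,5-dioxohexanoate | COC(=O)CC(=O)CC(C)=O | starting material
9 | (S)-17-(tert-butyldimethylsilyloxy)-1-(1H-imidazol-1-yl)octadecan-1-one (acyl imidazolide, not isolated) | C[C@H](O[Si](C)(C)C(C)(C)C)CCCCCCCCCCCCCCCC(=O)n1ccnc1 | intermediate
10 | trilithium 1-methoxyhexa-1,3,5-triene-1,3,5-tris(olate) (trianion of 8, not isolated) | [Li+].[Li+].[Li+].C=C([O-])C=C([O-])C=C([O-])OC | intermediate
11 | methyl (23S)-23-(tert-butyldimethylsilyloxy)-3,5,7-trioxotetracosanoate (key-step precursor) | C[C@H](O[Si](C)(C)C(C)(C)C)CCCCCCCCCCCCCCCC(=O)CC(=O)CC(=O)CC(=O)OC | intermediate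
12 | methyl 2-hydroxy-2-[(16S)-16-(tert-butyldimethylsilyloxy)heptadecyl]-4,6-dioxocyclohexane-1-carboxylate (cyclic aldol adduct, ring centres undefined, not isolated) | C[C@H](O[Si](C)(C)C(C)(C)C)CCCCCCCCCCCCCCCC1(O)CC(=O)CC(=O)C1C(=O)OC | intermediate
13 | methyl 2,4-dihydroxy-6-[(16S)-16-(tert-butyldimethylsilyloxy)heptadecyl]benzoate (key-step product) | C[C@H](O[Si](C)(C)C(C)(C)C)CCCCCCCCCCCCCCCc1cc(O)cc(O)c1C(=O)OC | intermediate
14 | 2,4-dihydroxy-6-[(16S)-16-(tert-butyldimethylsilyloxy)heptadecyl]benzoic acid (not isolated) | C[C@H](O[Si](C)(C)C(C)(C)C)CCCCCCCCCCCCCCCc1cc(O)cc(O)c1C(=O)O | intermediate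
15 | 5-[(16S)-16-(tert-butyldimethylsilyloxy)heptadecyl]benzene-1,3-diol (not isolated) | C[C@H](O[Si](C)(C)C(C)(C)C)CCCCCCCCCCCCCCCc1cc(O)cc(O)c1 | intermediate
16 | Hansfordiol A, 5-[(16S)-16-hydroxyheptadecyl]benzene-1,3-diol | C[C@H](O)CCCCCCCCCCCCCCCc1cc(O)cc(O)c1 | target

**Totals**
Total step count: 7. Longest linear sequence: 7 steps (1 to 4 to 5 to 6 to 7 to 11 to 13 to 16); 2 and 8 enter as purchased partners.

**Steps most likely to fail**

Step 6 (key step). The tetraketide may close in the wrong mode: lactonization of the C5 enol onto the ester to a 4-hydroxy-2-pyranone, or Claisen closure from C6 onto C1. The aldol adduct may also be slow to dehydrate; methanolic HCl would then complete the dehydration, and the accompanying loss of the silyl ether would be harmless because step 7 removes it anyway. Fallback: the carboxyl end is locked in a dioxinone before the ring is made, so that neither the Claisen nor the lactone pathway exists. Commercial 2,2,6-trimethyl-4H-1,3-dioxin-4-one is deprotonated with LiN(SiMe3)2 (THF, −78 °C) and C-acetylated with acetyl chloride to give 2,2-dimethyl-6-(2-oxopropyl)-4H-1,3-dioxin-4-one F1. Its dianion (LiN(i-Pr)2, THF, −78 °C) is acylated at the terminal carbon by 9, made from 7 as in step 5, to give 6-[(20S)-20-(tert-butyldimethylsilyloxy)-2,4-dioxohenicosyl]-2,2-dimethyl-4H-1,3-dioxin-4-one F2. Et3N in CH2Cl2 should then bring about the same C2-to-C7 aldol dehydration and give 7-hydroxy-5-[(16S)-16-(tert-butyldimethylsilyloxy)heptadecyl]-2,2-dimethyl-4H-1,3-benzodioxin-4-one F3. Methanolysis (Cs2CO3, MeOH) opens the acetonide ester to 13. The fallback sets out from 7 (through 9), bypasses steps 5 and 6, and comes back at 13.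

Step 5. Proton transfer from the forming, more acidic triketo ester and from imidazole may quench the trianion before acylation is complete, and O-acylation or double acylation may compete. Fallback: the polyanion is replaced by a neutral silyl polyenol ether. Acid 7 is converted with 1-chloro-N,N,2-trimethylprop-1-en-1-amine (CH2Cl2, rt, neutral conditions) into (S)-17-(tert-butyldimethylsilyloxy)octadecanoyl chloride F4. Ester 8 is silylated stepwise (Me3SiCl/Et3N, then twice LiN(i-Pr)2/Me3SiCl) to 1-methoxy-1,3,5-tris(trimethylsilyloxy)hexa-1,3,5-triene F5 (mixture of double-bond isomers). F4 and F5 are combined in CH2Cl2 at −78 °C to rt in a vinylogous Mukaiyama-type C-acylation at the terminal carbon, and mild aqueous work-up hydrolyses the two remaining silyl enol ethers to give 11. The fallback sets out from 7 and 8 and comes back at 11.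

Step 4. Over-oxidation of the chain, loss of the silyl ether in the acidic periodate medium, or stalling at the alpha-keto acid stage may erode the cleavage. Fallback: the cleavage is moved from the alkyne to an alkene and the oxidation is split into two mild stages. Alkyne 6 is semihydrogenated (H2, Pd/CaCO3 poisoned with Pb(OAc)2, quinoline, hexane) to (S)-tert-butyldimethyl(nonadec-18-en-2-yloxy)silane F6. Ozonolysis (O3, CH2Cl2, −78 °C; then Me2S) gives (S)-17-(tert-butyldimethylsilyloxy)octadecanal F7. Pinnick oxidation (NaClO2, NaH2PO4, 2-methylbut-2-ene, t-BuOH/H2O) gives 7. The fallback sets out from 6 and comes back at 7.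

**Further compounds**
F1 | step 6 | 2,2-dimethyl-6-(2-oxopropyl)-4H-1,3-dioxin-4-one | CC(=O)CC1=CC(=O)OC(C)(C)O1
F2 | step 6 | 6-[(20S)-20-(tert-butyldimethylsilyloxy)-2,4-dioxohenicosyl]-2,2-dimethyl-4H-1,3-dioxin-4-one | C[C@H](O[Si](C)(C)C(C)(C)C)CCCCCCCCCCCCCCCC(=O)CC(=O)CC1=CC(=O)OC(C)(C)O1
F3 | step 6 | 7-hydroxy-5-[(16S)-16-(tert-butyldimethylsilyloxy)heptadecyl]-2,2-dimethyl-4H-1,3-benzodioxin-4-one | C[C@H](O[Si](C)(C)C(C)(C)C)CCCCCCCCCCCCCCCc1cc(O)cc2OC(C)(C)OC(=O)c12
F4 | step 5 | (S)-17-(tert-butyldimethylsilyloxy)octadecanoyl chloride | C[C@H](O[Si](C)(C)C(C)(C)C)CCCCCCCCCCCCCCCC(=O)Cl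
F5 | step 5 | 1-methoxy-1,3,5-tris(trimethylsilyloxy)hexa-1,3,5-triene (double-bond geometry undefined) | COC(O[Si](C)(C)C)=CC(O[Si](C)(C)C)=CC(O[Si](C)(C)C)=C
F6 | step 4 | (S)-tert-butyldimethyl(nonadec-18-en-2-yloxy)silane | C[C@H](O[Si](C)(C)C(C)(C)C)CCCCCCCCCCCCCCCC=C
F7 | step 4 | (S)-17-(tert-butyldimethylsilyloxy)octadecanal | C[C@H](O[Si](C)(C)C(C)(C)C)CCCCCCCCCCCCCCCC=O
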